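**Retrosynthetic overview**
1. Target ⇒ (global O-debenzylation, then alcohol oxidation) bis-carbinol ⇒ cut both aryl–C(O) bonds: 2 × 2,4-bis(benzyloxy)phenyllithium + meso-2,3-bis[4-(benzyloxy)benzyl]succinaldehyde.
2. meso-Dialdehyde ⇒ meso-1,4-diol ⇒ cis-α,β-dibenzyl-γ-butyrolactone (cis on the ring equals meso in the open chain).
3. cis-Lactone ⇒ face-selective hydrogenation of the (E)-α-benzylidene-β-benzyl lactone ⇒ key C–C bond: intermolecular aldol of the β-benzyl lactone enolate with 4-(benzyloxy)benzaldehyde.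
4. β-Benzyl lactone ⇒ Stobbe (aldol–lactonisation) condensation of diethyl succinate with the same aldehyde.
5. Rings: all four arenes are bought. The only ring made is the temporary butyrolactone template, closed in step 3 and opened in step 7.

Assumption: the molecule is constitutionally symmetric and the two written descriptors work out as (2S,3R), which is the same as (2R,3S). This is the meso, achiral diastereomer, so the task is meso-versus-dl control and racemic intermediates are legitimate.

**Step 1**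
Reactants: 1 4-(benzyloxy)benzaldehyde; 2 diethyl succinate
Product: 4 (E)-4-[4-(benzyloxy)phenyl]-3-(ethoxycarbonyl)but-3-enoic acid, via paraconic ester lactone 3 (not isolated)
Conditions: KOtBu (1.2 equiv), 2 (1.5 equiv), t-BuOH, reflux, 3 h; then 2 M HCl
Reagents that add atoms: none
Why: Stobbe condensation, in which the succinate enolate adds to the non-enolisable aldehyde in an aldol step, the alkoxide lactonises to 3, and irreversible E1cB opening to the carboxylate drives the reaction, stops it after one condensation and gives the E alkene (aryl anti to the ester) with no stereocentre formed.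

**Step 2**
Reactants: 4 (E)-4-[4-(benzyloxy)phenyl]-3-(ethoxycarbonyl)but-3-enoic acid
Product: 5 rac-4-[4-(benzyloxy)phenyl]-3-(ethoxycarbonyl)butanoic acid
Conditions: H2 (5 bar), [Rh(cod)(dppb)]BF4 (1 mol %), MeOH, 25 °C
Reagents that add atoms: none
Why: Carboxyl-directed homogeneous hydrogenation with a cationic rhodium diphosphine catalyst saturates the itaconate-type alkene without the aryl benzyl ether hydrogenolysis that Pd/C would cause, and the racemic new stereocentre is harmless because the target is meso.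

**Step 3**
Reactants: 5 rac-4-[4-(benzyloxy)phenyl]-3-(ethoxycarbonyl)butanoic acid
Product: 7 rac-4-[4-(benzyloxy)benzyl]dihydrofuran-2(3H)-one, via hydroxy acid 6 (not isolated)
Conditions: KOH (1.0 equiv), EtOH; CaCl2, NaBH4, EtOH, −10 °C to rt; then 3 M HCl, rt
Reagents that add atoms: none
Why: Chemoselective borohydride reduction, in which Ca(BH4)2 reduces the ester while the potassium carboxylate is inert, followed by acid lactonisation of 6 to the five-membered ring with the benzyl group on the β-carbon.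

**Step 4**
Reactants: 7 rac-4-[4-(benzyloxy)benzyl]dihydrofuran-2(3H)-one; 1 4-(benzyloxy)benzaldehyde
Product: 9 rac-(3,4-trans)-4-[4-(benzyloxy)benzyl]-3-{[4-(benzyloxy)phenyl](hydroxy)methyl}dihydrofuran-2(3H)-one (both carbinol epimers), via lithium enolate 8 (not isolated)
Conditions: LiN(SiMe3)2 (1.1 equiv), THF, −78 °C, 45 min; then 1 (1.1 equiv), −78 °C, 1 h; AcOH quench at −78 °C
Reagents that add atoms: none
Why: Intermolecular aldol addition of a preformed lactone enolate to a non-enolisable aldehyde forms the second benzylic C–C bond anti to the C4 benzyl group, and the C3 and carbinol centres are erased in step 5, so their ratio does not matter.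

**Step 5**
Reactants: 9 aldol adduct (both carbinol epimers)
Product: 11 rac-(E)-4-[4-(benzyloxy)benzyl]-3-[4-(benzyloxy)benzylidene]dihydrofuran-2(3H)-one, via aldol acetate 10 (not isolated)
Conditions: Ac2O, Et3N, DMAP (cat.), CH2Cl2, rt; then DBU, rt to 40 °C
Reagents that add atoms: none
Why: Acetylation followed by E1cB elimination (aldol condensation completed) brings both carbinol epimers to the conjugated, thermodynamically preferred E-benzylidene lactone, and an acetate is used because a p-alkoxybenzylic sulfonate would ionise.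

**Step 6**
Reactants: 11 rac-(E)-4-[4-(benzyloxy)benzyl]-3-[4-(benzyloxy)benzylidene]dihydrofuran-2(3H)-one
Product: 12 rac-(3R,4S)-3,4-bis(4-hydroxybenzyl)dihydrofuran-2(3H)-one (cis)
Conditions: H2 (1 atm), 10% Pd/C, EtOAc–EtOH, rt; recrystallise to remove the minor trans isomer
Reagents that add atoms: none
Why: Heterogeneous syn hydrogenation with concurrent benzyl ether hydrogenolysis, in which allylic 1,3-strain with the E-aryl group forces the C4 benzyl group pseudoaxial so that hydrogen arrives on the opposite face and the new C3 benzyl group ends up cis to it (any isomerisation to the endocyclic butenolide also gives cis by syn addition).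

**Step 7**
Reactants: 12 rac-(3R,4S)-3,4-bis(4-hydroxybenzyl)dihydrofuran-2(3H)-one
Product: 13 meso-(2R,3S)-2,3-bis(4-hydroxybenzyl)butane-1,4-diol
Conditions: LiAlH4 (4 equiv), THF, 0 °C (12 added to the hydride), then rt 1 h; 1 M HCl work-up
Reagents that add atoms: none
Why: LiAlH4 lactone reduction is much faster than enolisation, so both stereocentres are kept and opening the cis ring gives a diol with an internal mirror plane.

**Step 8**
Reactants: 13 meso-(2R,3S)-2,3-bis(4-hydroxybenzyl)butane-1,4-diol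
Product: 14 meso-(2R,3S)-2,3-bis[4-(benzyloxy)benzyl]butane-1,4-diol
Conditions: BnBr (2.1 equiv), K2CO3 (3 equiv), acetone, reflux; recrystallise
Reagents that add atoms: benzyl bromide BrCc1ccccc1
Why: Williamson ether synthesis in which K2CO3 deprotonates only the phenols and not the primary alcohols, carried out on a compound with no epimerisable centre so the re-protection is stereochemically safe.

**Step 9**
Reactants: 14 meso-(2R,3S)-2,3-bis[4-(benzyloxy)benzyl]butane-1,4-diol
Product: 16 meso-(2R,3S)-2,3-bis[4-(benzyloxy)benzyl]butanedial, via bis(alkoxysulfonium) salt 15 (not isolated)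
Conditions: (COCl)2 (3 equiv), DMSO (6 equiv), CH2Cl2, −78 °C; 14; then i-Pr2NEt (10 equiv), −78 to −30 °C; cold pH 7 buffer; used crude at once
Reagents that add atoms: none
Why: Swern oxidation activates both hydroxyls as 15 before any base is present, so no hydroxy aldehyde can close to a lactol and over-oxidise to the lactone, and the hindered base at low temperature leaves the α-stereocentres untouched.

**Step 10**
Reactants: 17 4-bromoresorcinol
Product: 18 2,4-bis(benzyloxy)-1-bromobenzene
Conditions: BnBr (2.2 equiv), K2CO3 (3 equiv), DMF, 60 °C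
Reagents that add atoms: benzyl bromide BrCc1ccccc1
Why: Double Williamson ether synthesis on two acidic phenols, with the aryl bromide inert under these conditions.

**Step 11**
Reactants: 16 meso-(2R,3S)-2,3-bis[4-(benzyloxy)benzyl]butanedial; 18 2,4-bis(benzyloxy)-1-bromobenzene
Product: 20 (2R,3S)-1,4-bis[2,4-bis(benzyloxy)phenyl]-2,3-bis[4-(benzyloxy)benzyl]butane-1,4-diol (carbinol epimers), via aryllithium 19 (not isolated)
Conditions: 18 (4 equiv), n-BuLi (4 equiv), THF, −78 °C, 30 min; 16 in THF added dropwise, −78 to −30 °C; H2O quench; Et3N-deactivated silica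
Reagents that add atoms: none
Why: Bromine–lithium exchange followed by two-directional 1,2-addition of the aryllithium to the aldehydes, which outruns α-deprotonation so C2 and C3 keep their configuration, while the unselective carbinol centres are erased in step 12.

**Step 12**
Reactants: 20 bis-carbinol (carbinol epimers)
Product: 21 meso-(2R,3S)-1,4-bis[2,4-bis(benzyloxy)phenyl]-2,3-bis[4-(benzyloxy)benzyl]butane-1,4-dione
Conditions: Dess–Martin periodinane (3 equiv), NaHCO3 (12 equiv), CH2Cl2, 0 °C to rt; recrystallise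
Reagents that add atoms: none
Why: Buffered Dess–Martin oxidation converts both electron-rich benzylic alcohols to ketones without acid (which would close the diol to a 2,5-diaryltetrahydrofuran) and without base (which would epimerise C2 and C3), and all carbinol epimers converge on one meso diketone.

**Step 13**
Reactants: 21 meso hexabenzyl ether diketone
Product: 22 meso-(2R,3S)-1,4-bis(2,4-dihydroxyphenyl)-2,3-bis(4-hydroxybenzyl)butane-1,4-dione (target)
Conditions: H2 (1 atm), 10% Pd/C, THF–MeOH 1:1, rt; filter, crystallise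
Reagents that add atoms: none
Why: Neutral catalytic hydrogenolysis removes all six aryl benzyl ethers without the acid that would cause Paal–Knorr furan formation or the base that would cause epimerisation, and the strongly donor-substituted, hydrogen-bonded aryl ketones are not reduced at 1 atm.

**Compound list**
1 | 4-(benzyloxy)benzaldehyde | O=Cc1ccc(OCc2ccccc2)cc1 | starting material
2 | diethyl succinate | CCOC(=O)CCC(=O)OCC | starting material
3 | ethyl 2-[4-(benzyloxy)phenyl]-5-oxotetrahydrofuran-3-carboxylate (paraconic ester lactone) | CCOC(=O)C1CC(=O)OC1c1ccc(OCc2ccccc2)cc1 | intermediate (not isolated)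
4 | (E)-4-[4-(benzyloxy)phenyl]-3-(ethoxycarbonyl)but-3-enoic acid | OC(=O)C/C(C(=O)OCC)=C\c1ccc(OCc2ccccc2)cc1 | intermediate
5 | rac-4-[4-(benzyloxy)phenyl]-3-(ethoxycarbonyl)butanoic acid | OC(=O)CC(Cc1ccc(OCc2ccccc2)cc1)C(=O)OCC | intermediate
6 | rac-4-[4-(benzyloxy)phenyl]-3-(hydroxymethyl)butanoic acid | OC(=O)CC(CO)Cc1ccc(OCc2ccccc2)cc1 | intermediate (not isolated)
7 | rac-4-[4-(benzyloxy)benzyl]dihydrofuran-2(3H)-one | O=C1CC(Cc2ccc(OCc3ccccc3)cc2)CO1 | intermediate
8 | lithium enolate of 7 | [Li+].[O-]C1=CC(Cc2ccc(OCc3ccccc3)cc2)CO1 | intermediate (not isolated)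
9 | rac-(3,4-trans)-4-[4-(benzyloxy)benzyl]-3-{[4-(benzyloxy)phenyl](hydroxy)methyl}dihydrofuran-2(3H)-one, carbinol epimers (one enantiomer drawn) | O=C1OC[C@@H](Cc2ccc(OCc3ccccc3)cc2)[C@@H]1C(O)c1ccc(OCc2ccccc2)cc1 | intermediate
10 | acetate of 9 | O=C1OC[C@@H](Cc2ccc(OCc3ccccc3)cc2)[C@@H]1C(OC(C)=O)c1ccc(OCc2ccccc2)cc1 | intermediate (not isolated)
11 | rac-(E)-4-[4-(benzyloxy)benzyl]-3-[4-(benzyloxy)benzylidene]dihydrofuran-2(3H)-one | O=C1OCC(Cc2ccc(OCc3ccccc3)cc2)/C1=C\c1ccc(OCc2ccccc2)cc1 | intermediate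
12 | rac-(3R,4S)-3,4-bis(4-hydroxybenzyl)dihydrofuran-2(3H)-one, cis (one enantiomer drawn) | O=C1OC[C@@H](Cc2ccc(O)cc2)[C@H]1Cc1ccc(O)cc1 | intermediate
13 | meso-(2R,3S)-2,3-bis(4-hydroxybenzyl)butane-1,4-diol | OC[C@@H](Cc1ccc(O)cc1)[C@@H](Cc1ccc(O)cc1)CO | intermediate
14 | meso-(2R,3S)-2,3-bis[4-(benzyloxy)benzyl]butane-1,4-diol | OC[C@@H](Cc1ccc(OCc2ccccc2)cc1)[C@@H](Cc1ccc(OCc2ccccc2)cc1)CO | intermediate
15 | bis(dimethylalkoxysulfonium) dichloride of 14 | C[S+](C)OC[C@@H](Cc1ccc(OCc2ccccc2)cc1)[C@@H](Cc1ccc(OCc2ccccc2)cc1)CO[S+](C)C.[Cl-].[Cl-] | intermediate (not isolated)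
16 | meso-(2R,3S)-2,3-bis[4-(benzyloxy)benzyl]butanedial | O=C[C@@H](Cc1ccc(OCc2ccccc2)cc1)[C@@H](Cc1ccc(OCc2ccccc2)cc1)C=O | intermediate
17 | 4-bromoresorcinol | Oc1ccc(Br)c(O)c1 | starting material
18 | 2,4-bis(benzyloxy)-1-bromobenzene | Brc1ccc(OCc2ccccc2)cc1OCc1ccccc1 | intermediate
19 | [2,4-bis(benzyloxy)phenyl]lithium | [Li]c1ccc(OCc2ccccc2)cc1OCc1ccccc1 | intermediate (not isolated)
20 | (2R,3S)-1,4-bis[2,4-bis(benzyloxy)phenyl]-2,3-bis[4-(benzyloxy)benzyl]butane-1,4-diol, carbinol epimers | OC(c1ccc(OCc2ccccc2)cc1OCc1ccccc1)[C@@H](Cc1ccc(OCc2ccccc2)cc1)[C@@H](Cc1ccc(OCc2ccccc2)cc1)C(O)c1ccc(OCc2ccccc2)cc1OCc1ccccc1 | intermediate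
21 | meso-(2R,3S)-1,4-bis[2,4-bis(benzyloxy)phenyl]-2,3-bis[4-(benzyloxy)benzyl]butane-1,4-dione | O=C(c1ccc(OCc2ccccc2)cc1OCc1ccccc1)[C@@H](Cc1ccc(OCc2ccccc2)cc1)[C@@H](Cc1ccc(OCc2ccccc2)cc1)C(=O)c1ccc(OCc2ccccc2)cc1OCc1ccccc1 | intermediate
22 | meso-(2R,3S)-1,4-bis(2,4-dihydroxyphenyl)-2,3-bis(4-hydroxybenzyl)butane-1,4-dione | O=C(c1ccc(O)cc1O)[C@@H](Cc1ccc(O)cc1)[C@@H](Cc1ccc(O)cc1)C(=O)c1ccc(O)cc1O | target

**Totals**
Total steps: 13. Longest linear sequence: 12 (steps 1–9 and 11–13; step 10 is the side branch).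

**Three steps most likely to fail**

Step 6 (the cis/trans ratio of the hydrogenation may be too low). The fallback sets C3 by kinetic enolate protonation instead of hydrogenation and sets out from 11.
- 1,4-Hydride addition with LiBH(s-Bu)3 in THF at −78 °C gives the lithium enolate of the saturated lactone F1.
- F1 is protonated in the flask by 2,6-di-tert-butyl-4-methylphenol on the face away from the C4 benzyl group. This gives rac-(3R,4S)-3,4-bis[4-(benzyloxy)benzyl]dihydrofuran-2(3H)-one F2 with both benzyl ethers intact.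
- LiAlH4 in THF at 0 °C opens it to 14, where the route is rejoined. Steps 7 and 8 are skipped.

Step 9 (dialdehyde 16 may epimerise or cyclodehydrate to the 3,4-dibenzylfuran). The fallback raises the two termini to the acid level one at a time and makes the ketones by acyl substitution, so no 1,4-dialdehyde is ever present. It sets out from 14.
- TEMPO (cat.)/PhI(OAc)2 in CH2Cl2 gives, by oxidative lactonisation, the cis-lactone bis(benzyl ether) F2.
- Me3Al/MeNHOMe·HCl in CH2Cl2 opens it to rac-(2S,3R)-2,3-bis[4-(benzyloxy)benzyl]-4-hydroxy-N-methoxy-N-methylbutanamide F3.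
- TEMPO/PhI(OAc)2 in MeCN–water, applied at once, takes the primary alcohol to rac-(2R,3S)-2,3-bis[4-(benzyloxy)benzyl]-4-[methoxy(methyl)amino]-4-oxobutanoic acid F4.
- EDC·HCl, HOBt, N-methylmorpholine and MeNHOMe·HCl give meso-(2R,3S)-2,3-bis[4-(benzyloxy)benzyl]-N1,N4-dimethoxy-N1,N4-dimethylbutanediamide F5.
- Aryllithium 19 (3 equiv, THF, −78 to −20 °C, cold dilute acid quench) converts it to 21, where the route is rejoined. Steps 11 and 12 are skipped.

Step 11 (after the first addition the γ-alkoxide can close onto the second aldehyde as a lactolate, so the second addition stalls, or the aryllithium decays on warming). The fallback sets out from 16.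
- Pinnick oxidation (NaClO2, NaH2PO4, 2-methyl-2-butene, t-BuOH–water) gives meso-(2R,3S)-2,3-bis[4-(benzyloxy)benzyl]butanedioic acid F6.
- Double amidation (EDC·HCl, HOBt, N-methylmorpholine, MeNHOMe·HCl) gives the meso bis-Weinreb amide F5.
- Its stable chelated adducts with 19 release 21 on quench, where the route is rejoined. Step 12 is skipped.

**Further compounds**
F1 | step 6 | lithium enolate of 3,4-bis[4-(benzyloxy)benzyl]dihydrofuran-2(3H)-one (racemic at C4) | [Li+].[O-]C1=C(Cc2ccc(OCc3ccccc3)cc2)C(Cc2ccc(OCc3ccccc3)cc2)CO1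
F2 | step 6 | rac-(3R,4S)-3,4-bis[4-(benzyloxy)benzyl]dihydrofuran-2(3H)-one (cis) | O=C1OC[C@@H](Cc2ccc(OCc3ccccc3)cc2)[C@H]1Cc1ccc(OCc2ccccc2)cc1
F3 | step 9 | rac-(2S,3R)-2,3-bis[4-(benzyloxy)benzyl]-4-hydroxy-N-methoxy-N-methylbutanamide | CON(C)C(=O)[C@@H](Cc1ccc(OCc2ccccc2)cc1)[C@@H](Cc1ccc(OCc2ccccc2)cc1)CO
F4 | step 9 | rac-(2R,3S)-2,3-bis[4-(benzyloxy)benzyl]-4-[methoxy(methyl)amino]-4-oxobutanoic acid | CON(C)C(=O)[C@@H](Cc1ccc(OCc2ccccc2)cc1)[C@@H](Cc1ccc(OCc2ccccc2)cc1)C(=O)O
F5 | step 9 | meso-(2R,3S)-2,3-bis[4-(benzyloxy)benzyl]-N1,N4-dimethoxy-N1,N4-dimethylbutanediamide | CON(C)C(=O)[C@@H](Cc1ccc(OCc2ccccc2)cc1)[C@@H](Cc1ccc(OCc2ccccc2)cc1)C(=O)N(C)OC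
F6 | step 11 | meso-(2R,3S)-2,3-bis[4-(benzyloxy)benzyl]butanedioic acid | OC(=O)[C@@H](Cc1ccc(OCc2ccccc2)cc1)[C@@H](Cc1ccc(OCc2ccccc2)cc1)C(=O)O
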